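**Assumptions.** The target has no stereocentres, so no stereocontrol is needed. Sulfate esters are drawn as free hydrogen sulfates, as in the target SMILES; in practice they are handled as Bu4N+ salts (step 2) or K+ salts (storage), and counter-ions are not tracked.

## Retrosynthetic overview

1. Target 4 ⇒ C3–O disconnection: direct C3–H sulfoxylation of apigenin 7,4'-di-O-sulfate 2, so the C–O bond is made with the sulfate already attached.
2. 2 ⇒ apigenin 1 by O-sulfation of the 7-OH and 4'-OH; the chelated 5-OH stays free.
3. No ring is formed: rings A, C and B are bought intact as apigenin, and the 7- and 4'-sulfates of the target act as the protecting groups during the C–O step.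

## Route

**Step 1**
Reactants: 1 apigenin
Product: 2 apigenin 7,4'-di-O-sulfate
Conditions: SO3·pyridine (2.4 equiv), pyridine, 25→45 °C; isolated as the bis(Bu4N) salt (ion-pair extraction, Sephadex LH-20)
Reagents that add atoms: sulfur trioxide–pyridine complex, O=S(=O)([O-])[n+]1ccccc1
Why: Phenol O-sulfation with an SO3–amine complex takes the acidic, unhindered 7-OH and 4'-OH, while the 5-OH is locked in its hydrogen bond to C4=O and does not react with a limited amount of reagent.

**Step 2**
Reactants: 2 apigenin 7,4'-di-O-sulfate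
Product: 4 kaempferol 3,7,4'-tri-O-sulfate, via cis-2,3-cyclic sulfate adduct 3 (not isolated)
Conditions: PhIO (1.5 equiv) and SO3·pyridine (1.5 equiv) premixed in MeCN, 4 Å MS, 0 °C, 30 min; then 2 [(Bu4N)2 salt], 0→25 °C; aq. Na2S2O3 quench, C18/Sephadex LH-20
Reagents that add atoms: iodosylbenzene, O=Ic1ccccc1; sulfur trioxide–pyridine complex, O=S(=O)([O-])[n+]1ccccc1
Why: Proposed new method: the pyridine-ligated iodine(III) sulfate made in situ from PhIO and SO3·pyridine should be attacked by C3 of the enol-ether-polarised C2=C3 bond (the C2 oxocarbenium is stabilised by O1 and the 4'-oxygenated aryl ring), the iodine-bound sulfate then closes onto C2 and couples to C3 with loss of PhI to give cyclic sulfate 3, whose ketal-type C2–O bond ionises and loses H-3 to pyridine (E1) to leave the C3–OSO3 ester on the restored pyranone, while the chelated ortho-acyl 5-OH and the two aryl sulfate groups are poor ligands for iodine(III); the closest known reaction types are the iodosylbenzene–SO3 syn-addition to alkenes that gives cyclic sulfates, Koser-type α-sulfonyloxylation of ketones and the iodine(III)-mediated C3-hydroxylation of flavones, but a vinylic C–H to C–OSO3 conversion on a chromone has not been shown.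

## Compound list

1 | apigenin (5,7,4'-trihydroxyflavone) | O=c1cc(-c2ccc(O)cc2)oc2cc(O)cc(O)c12 | starting material
2 | apigenin 7,4'-di-O-sulfate | O=c1cc(-c2ccc(OS(=O)(=O)O)cc2)oc2cc(OS(=O)(=O)O)cc(O)c12 | intermediate
3 | cis-2,3-cyclic sulfate adduct of 2 (5-hydroxy-4-oxoflavan-2,3-diyl cyclic sulfate 7,4'-bis(hydrogen sulfate); racemic, one enantiomer drawn) | O=C1c2c(O)cc(OS(=O)(=O)O)cc2O[C@]2(c3ccc(OS(=O)(=O)O)cc3)OS(=O)(=O)O[C@H]12 | intermediate
4 | kaempferol 3,7,4'-tri-O-sulfate | O=c1c(OS(=O)(=O)O)c(-c2ccc(OS(=O)(=O)O)cc2)oc2cc(OS(=O)(=O)O)cc(O)c12 | target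

## Step count and risks

Total step count: 2. Longest linear sequence: 2.

The route has only two steps, so both are ranked here; there is no third step to list.

**1. Step 2 (the proposed new C3–H sulfoxylation), most likely to fail.** The main failure modes are:
- the iodane attacks the A ring (C6/C8) or oxidises the 5-OH phenol instead of C3;
- the reaction stalls at a 3-(phenyliodonio)flavone that does not couple with sulfate;
- the C2=C3 bond of this vinylogous ester is too weak a nucleophile;
- acid formed in the reaction strips an aryl sulfate.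

Fallback (known chemistry; the C3–O bond is made by dioxirane oxygen transfer on a protected flavone and all sulfates are put on last). It sets out from 1 and comes back to the route at 4. Apigenin 1 is perbenzylated (BnBr, K2CO3, DMF, 80 °C) to 5,7,4'-tri-O-benzylapigenin F1. Dimethyldioxirane in acetone/CH2Cl2 (0 °C→rt) epoxidises C2=C3 to the 2,3-epoxide of tri-O-benzylapigenin F2. Catalytic p-TsOH opens this to 5,7,4'-tri-O-benzylkaempferol F3. Hydrogenolysis (H2, Pd/C, EtOAc/MeOH) gives kaempferol F4. Carbodiimide sulfation (Bu4N HSO4, DCC, pyridine) then sulfates the 3-, 7- and 4'-OH but not the chelated 5-OH, giving 4.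

**2. Step 1 (selective disulfation).** The risk is a mixture of mono- and disulfates with traces of 5-O-sulfate, and a difficult separation of very polar salts.

Fallback (protected sulfate diesters in place of direct SO3 transfer). It sets out from 1 and comes back at 2. Apigenin 1 is treated with 2,2,2-trichloroethyl chlorosulfate (2.2 equiv, Et3N, DMAP, THF, 0 °C→rt) to give the neutral, silica-purifiable apigenin 7,4'-bis(2,2,2-trichloroethyl sulfate) F5. Zn dust with HCO2NH4 in MeOH at rt removes both trichloroethyl groups to give 2, which is exchanged to the Bu4N+ salt.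

## Further compounds

F1 | step 2 | 5,7,4'-tri-O-benzylapigenin | O=c1cc(-c2ccc(OCc3ccccc3)cc2)oc2cc(OCc3ccccc3)cc(OCc3ccccc3)c12
F2 | step 2 | 2,3-epoxide of 5,7,4'-tri-O-benzylapigenin (racemic, one enantiomer drawn) | O=C1c2c(OCc3ccccc3)cc(OCc3ccccc3)cc2O[C@]2(c3ccc(OCc4ccccc4)cc3)O[C@H]12
F3 | step 2 | 5,7,4'-tri-O-benzylkaempferol | O=c1c(O)c(-c2ccc(OCc3ccccc3)cc2)oc2cc(OCc3ccccc3)cc(OCc3ccccc3)c12
F4 | step 2 | kaempferol | O=c1c(O)c(-c2ccc(O)cc2)oc2cc(O)cc(O)c12
F5 | step 1 | apigenin 7,4'-bis(2,2,2-trichloroethyl sulfate) | O=c1cc(-c2ccc(OS(=O)(=O)OCC(Cl)(Cl)Cl)cc2)oc2cc(OS(=O)(=O)OCC(Cl)(Cl)Cl)cc(O)c12
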